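| setting | zeta | eta | theta | beta | alpha |
|---|---|---|---|---|---|
| J | 0.0800 M | 0.0400 M | 0.120 M | 0.0800 M | 0.0800 M |
| X | 8.00 × 10⁻⁴ M | 8.00 × 10⁻⁴ M | 8.00 × 10⁻⁴ M | 4.00 × 10⁻⁴ M | 8.00 × 10⁻⁴ M |
| time |  |  |  |  | 58 min |

| run | time / min | [Q] / M |
|---|---|---|
| zeta run | 0.92 | 3 × 10⁻⁴ |
| zeta run | 1.8 | 0.0026 |
| zeta run | 3.3 | 0.0037 |
| zeta run | 6.3 | 0.0095 |
| zeta run | 12 | 0.0236 |
| zeta run | 23 | 0.0524 |
| eta run | 0.92 | 0.0016 |
| eta run | 1.8 | 0 |
| eta run | 3.3 | 0.0044 |
| eta run | 6.3 | 0.0108 |
| eta run | 12 | 0.0189 |
| eta run | 23 | 0.0264 |
| theta run | 0.92 | 0.0017 |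
| theta run | 1.8 | 0.0017 |
| theta run | 3.3 | 0.0039 |
| theta run | 6.3 | 0.0076 |
| theta run | 12 | 0.0355 |
| theta run | 23 | 0.0846 |
| beta run | 0.92 | 4 × 10⁻⁴ |
| beta run | 1.8 | 4 × 10⁻⁴ |
| beta run | 3.3 | 0 |
| beta run | 6.3 | 0.0029 |
| beta run | 12 | 0.0069 |
| beta run | 23 | 0.0256 |

(readings scatter by 0.001 M)

* order of the initial rate in [J], near the charge of the zeta run, the rate being that where two percent of its J are Q (one fixed amount of Q, the same in the runs compared)
* order of the initial rate in [X], near the charge of the zeta run, the rate being that where two percent of its J are Q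
* Q in the alpha run at 58 min, as a share of the J charged

- Overall: J -> Q, with X as catalyst.
- Constant volume, constant temperature.
- Bound and free are read together.
- An order is taken over about fifteen percent of the charge, up and down.

At early times the readings were too rough to give a rate: the beta run read 0 M at 3.3 min, against a scatter of 0.001 M. So I looked for the effect of X further along the curves and compared the beta run with the zeta run in two ways.

The first way went by the clock. At 12 min the beta run read 0.0069 M and the zeta run 0.0236 M, and taken as a rate ratio over the halved X this gave an order of 1.77.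

The second way went by amount. I defined the matched-amount time ratio as the time the beta run took to make a given amount of Q over the time the zeta run took to make the same amount; its inverse is a mean rate ratio. The beta run made 0.0069 M in 12 min, and interpolation put the zeta run there at 4.96 min. That gave a ratio of 2.42, and an order of 1.28, read over a halving of X.

The two ways parted, and the clock was the one that cheated. At 12 min the zeta run held more Q than the beta run, and the zeta run sped up as Q grew, from a mean of 0.00151 M min⁻¹ up to 6.3 min to 0.00262 M min⁻¹ after 12 min. This looked like autocatalysis. I committed to the order by amount. The alpha run has the charge of the zeta run, so I held it at 65.5% at 23 min, and I gave no figure for 58 min, which is later than the last reading.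

The forecast gave orders of −0.4 in J and 1.8 in X, and 91% for the alpha run, holding that “Q relieves the inhibition or activates the catalyst”. The flask gives −0.23, 1.6 and 28.5%.

    X + J ⇌ XJ, settled at all times (47.70 M⁻¹)
    XJ + X → Q + 2 X (8760 M⁻¹ min⁻¹)
    Q → Oz (0.02970 min⁻¹)
    J + Q → 2 Q (2.178 M⁻¹ min⁻¹)

The alpha run holds 28.5% of its J as Q at 58 min, less than the 65.5% read in the zeta run at 23 min, and the equations take Q on to Oz with a constant of 0.0297 min⁻¹. The inverse of the matched-amount ratio for the beta run is 0.413, beside a simulated rate ratio of 0.39. For the theta run the same rule, read at 0.0236 M, gives 9.57 min by interpolation, against 12 min in the zeta run, so a mean rate ratio of 1.25 as read, while the rate ratio of 0.93 for the theta run is taken where two percent of the J of the zeta run have turned.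

The earlier runs and the new flask are simulated on assumed constants, and the scatter is random.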